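The earlier runs and the new flask stem from a simulated flask on assumed constants, and the scatter is random.

The vessel is a closed, stirred, isothermal flask in which solid substrate dissolves, dissolved substrate meets partner to give target, and target can crystallise as solid product, while solid substrate can also pair off into homo dimer.

- teal: solid substrate 1 M; partner 2.5 M; run made earlier
- flask: solid substrate 1.0 M; partner 1.80 M; time 50 min

- teal (time / min: target / %, solid product / %): 3.00: 34, 2; 5.00: 54, 12; 8.00: 54, 17; 12.0: 54, 19; 15.0: 57, 18; 25.0: 58, 19; 40.0: 56, 19

(readings scatter by 1.5 percentage points)

- in percentages every species weighs as the solid substrate in it: one homo dimer counts as two
- for target the solid product is counted in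
- as a solid, counted per litre of solution: solid substrate, solid product
- the numbers in the tables scatter with a standard deviation of 1.5 percentage points
- steps under discussion: solid substrate <-> dissolved substrate; dissolved substrate + partner -> target; solid product <-> target; 2 solid substrate -> homo dimer
- at the start none of the solid substrate is in solution
- dissolved substrate means what is dissolved; the solid is not counted in it

- how much target and solid product together there is at 50 min, in percent of the solid substrate charged
- concentration of dissolved substrate in solution at 50 min, in percent of saturation

The teal readings form a ladder. On the first rung, teal target has nearly stopped climbing by 5.00 min; on the next, teal solid product levels by 12.0 min, earlier than the asked time, and it is already counted inside target, so it leaves the sum unmoved. On the last rung, from 12.0 min to 40.0 min, the teal sum shows no trend I can tell from a scatter of 1.5 percentage points, and I average those readings to 56.2%.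

The other 43.8% of the teal charge does not appear in that sum, and homo dimer is the other way out among the steps under discussion, so I define the pairing number m, the loss to pairing measured against capture through dissolving, as 2.16, taking the fraction that reaches target to be one over the square root of one plus m. This form joins two ends: small m gives the whole charge, and large m gives a fraction falling as one over the charge, the form I expect if pairing goes with the square of the solid. I assume that m ignores partner and scales with the charge squared.

In the flask, solid substrate is the limiting reagent, charged at less than partner, and its charge matches teal. So I commit to 56.2% and, taking the level teal sum as a sign that dissolved substrate has passed into target, to dissolved substrate near 0% of saturation.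

The forecast says 50% and 0%, reasoning that “Dissolved substrate then reacts away within minutes”; the flask gives 56.2% and 0%.

    solid substrate ⇌ dissolved substrate, rate k1*(cs1 - [dissolved substrate]) while solid is left; crystals form when [dissolved substrate] > cs1 (solubility = 0.640 M, k = 0.00380 s⁻¹)
    dissolved substrate + partner → target (k = 0.0150 M⁻¹ s⁻¹)
    solid product ⇌ target, rate k3*(cs3 - [target]) while solid is left; crystals form when [target] > cs3 (solubility = 0.380 M, k = 0.0230 s⁻¹)
    2 solid substrate → homo dimer (k = 0.00420 M⁻¹ s⁻¹)

The pairing number counts a real loss: this flask reaches 56.2%, but 100% without pairing and 98.6% with fast dissolving, so the shortfall comes from solid pairing off while it waits to dissolve, and homo dimer holds 43.8%. In a second flask, like this one but charged with 2.5 M of solid substrate, the pairing number grows from 2.16 to 13.5, which gives 26.3%; the computed value there is 27.9%.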